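## Analysis of the target

The target 24 is an achiral benzophenone. A carbonyl carbon joins C1' of a 2-hydroxy-4,6-dimethoxyphenyl ring (ring A) to C5 of a 7-hydroxy-2,2-dimethyl-2H-chromene, whose benzene ring is ring B and whose third ring is the pyran (O1, C2 with two methyl groups, C3=C4). There is no stereocentre, so every stereocentre that appears on the way is transient and needs no control. The sensitive features are the electron-rich C3=C4 bond (acid, electrophiles, oxidants), two free phenols (the C2' hydroxyl is hydrogen-bonded to the ketone), and a ketone with three ortho substituents, which is hard to make by acylation. The real difficulty is ring B: the acyl carbon at C5 lies meta to both oxygens (C7 and C8a), a position that electrophilic acylation of a resorcinol does not reach. Chromene annulation of a 5-substituted resorcinol would also prefer the carbon between the two oxygens and give the 5-oxy-7-carbon isomer. Ring A is an ordinary phloroglucinol pattern and can be bought with the bridging carbon attached. The plan reads ring B as a resorcinol whose C6–C7–C8–C8a unit is a 1,3-dioxygenated diene and whose C4a–C5 unit, with its two adjacent carbon substituents, is a disubstituted alkyne.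

## Retrosynthetic reasoning

**Unmasking the phenols, 24 from 23.** The two O–CH2 acetal bonds of 23 are cut last. Both phenols travel as methoxymethyl ethers because these survive organometallics, hydride, fluoride and base, and one mild acid step removes both.

**Ketone from carbinol, 23 from 22 from 21.** The C=O bond of the bridge is formed late by oxidation of diaryl carbinol 22, carried until then as silyl ether 21. As a ketone it would activate the alkyne from the wrong side in the ring-forming step and would compete with the C4 carbonyl in the hydride reduction. As a silyloxy carbinol it is electronically neutral.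

**The C3=C4 bond, 21 from 19 from 18.** The olefin of 21 is traced back to the C4 ketone of 18 through reduction to alcohol 19 and dehydration. The C4 oxygen is the activating carbonyl of the key step, so it is already present.

**The pyran ring, 18 from 17 from 16.** The O1–C2 bond is cut. Forward, the C8a phenoxide of 16 adds to the beta,beta-dimethyl enone on C4a to give 17. The remaining C7 hydroxyl is capped in the same flask to give 18, because a free para-hydroxyl would deactivate the ketone and make the later benzylic alcohol a quinone methide precursor.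

**Ring B, 16 from 9 and 13.** The C8a–C4a and C6–C5 bonds are cut. This gives the four-carbon diene 13 with oxygen on the future C7 and C8a, and alkyne 9, which already carries the enone carbons on C4a and the protected carbinol with ring A on C5. Forward, cycloadduct 14 loses methanol to the bis-silyl ether 15, which is hydrolysed to 16. All four substituents of ring B are placed in one regiodefined event, and the meta relationship of C5 to the oxygens follows from the connectivity of the two partners.

**The ynone, 9 from 8 from 5 and 6.** The bond between the alkyne terminus and the carbonyl carbon is cut. Forward, the acetylide 7 of alkyne 5 adds to aldehyde 6 and the doubly activated alcohol 8 is oxidized to 9.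

**The propargylic carbinol, 5 from 4 from 2 and 3, and 2 from 1.** The bond between the bridging carbon and the alkyne is cut to the protected ring A aldehyde 2 and ethynyl Grignard reagent 3. Their adduct 4 is silylated to 5. Aldehyde 2 is the phenol-protected form of commercial 1, so ring A needs no construction.

**The diene, 13 from 11 from 10.** O-Silylation of keto ester 10 gives enol ether 11, and a second O-silylation through dienolate 12 gives 13.

## Alternatives that were turned down

Alternative 1: The C1'–carbonyl and C2'–O bonds are cut. Forward, fluoride releases 3,5-dimethoxybenzyne A4 from the silyl triflate A3. The carboxylate of chromene acid A2 adds to the aryne carbon remote from the methoxy group, and the aryl anion takes the acyl group through a four-membered transition structure to give A1.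
- For: it is convergent, the ketone appears at the right oxidation level with the C2' hydroxyl free, and the methoxy group next to the aryne directs the addition the right way. On step count after the union it is stronger than the chosen route, since only one deprotection remains.
- Against: A2 has the ring B pattern that ordinary chromene annulation of a 5-substituted resorcinol disfavours, so the hard part of the molecule is moved into the starting material. The acyl shift must occur onto a hindered carbonyl, in competition with simple protonation of the aryl anion and with further arylation of the liberated phenoxide. The electron-rich C3=C4 bond is exposed to the aryne. A3 itself takes several steps.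
- Comparison: the chosen route is longer, but it builds the ring B pattern by connectivity instead of presupposing it.

Alternative 2: The C4a–C5 and C8–C8a bonds are cut. Forward, dimethyl malonate A7 adds to enone A6 under NaOMe and the methyl ketone enolate acylates a malonate ester group, giving dione A5. A5 would be aromatized to resorcinol ester A8.
- For: the materials are cheap, the condensation is robust and scalable, and the regiochemistry is unambiguous. On these points it is stronger than the chosen route.
- Against: the key step delivers only a bare ring B with two handles. Dehydrogenation of the dione next to an acid-labile acetal, differentiation of two phenols, conversion of the ester into the three pyran carbons, and attachment of ring A to a hindered formyl group followed by oxidation all remain. The two stereocentres of A5 are made only to be destroyed.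
- Comparison: the chosen cycloaddition gives ring B with the pyran carbons and ring A already attached, so its tail is much shorter.

Alternative 3: The C2'–C1', C6'–C5' and C2'–C3' bonds of ring A are cut. Forward, heating cyclobutenone A10 with the 1-methoxyalkyne A11 gives a vinylketene, which adds the alkyne, reopens and closes by electrocyclization to phenol A9.
- For: the mechanism fixes the regiochemistry and delivers the one free hydroxyl of ring A already differentiated from the two methoxy groups. On that point it is stronger than the chosen route, which needs a protecting group for this hydroxyl.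
- Against: ring A is not the problem, since 1 is commercial with this pattern. A11 already contains ring B with the difficult pattern of carbon on C5 and oxygen on C7, so that problem stays unsolved, and it is an acid-sensitive ynol ether with a propargylic silyloxy group. A10 must be prepared. Ketene intermediates are generated by heating in the presence of the chromene olefin. Desilylation and carbinol oxidation with a free phenol would follow.
- Comparison: the chosen route spends its ring-forming step on ring B, where the structure is hard.

Key step: step 8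

Remark on the chemistry: the target has no stereocentre; the bridging carbinol is carried as a racemate, and the other stereocentres formed on the way (steps 4 and 10, cycloadduct 14) are mixtures that are erased again.

## Route

Step 1
Reactants: 1 2-hydroxy-4,6-dimethoxybenzaldehyde
Product: 2 2-(methoxymethoxy)-4,6-dimethoxybenzaldehyde
Conditions: MOMCl, i-Pr2NEt, CH2Cl2, 0 °C to rt
Reagents that add atoms: chloromethyl methyl ether, COCCl
Why: O-alkylation of the phenol with the chloromethyl ether (Williamson-type acetal formation); the hydrogen-bonded hydroxyl reacts more slowly than a free phenol but is the only nucleophile present, and the aldehyde is untouched.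

Step 2
Reactants: 2 2-(methoxymethoxy)-4,6-dimethoxybenzaldehyde; 3 ethynylmagnesium bromide
Product: 4 1-[2-(methoxymethoxy)-4,6-dimethoxyphenyl]prop-2-yn-1-ol (racemic)
Conditions: THF, 0 °C to rt; then sat. aq. NH4Cl
Reagents that add atoms: none
Why: Grignard 1,2-addition of the alkynyl reagent to the aldehyde; the carbinol centre forms as a racemate and is destroyed in step 13, and the near-neutral quench avoids ionization of the electron-rich propargylic alcohol.

Step 3
Reactants: 4 1-[2-(methoxymethoxy)-4,6-dimethoxyphenyl]prop-2-yn-1-ol
Product: 5 tert-butyl{1-[2-(methoxymethoxy)-4,6-dimethoxyphenyl]prop-2-yn-1-yloxy}dimethylsilane (racemic)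
Conditions: TBSCl, imidazole, DMF, rt
Reagents that add atoms: tert-butyldimethylsilyl chloride, CC(C)(C)[Si](C)(C)Cl
Why: Imidazole-promoted silylation of the secondary alcohol; the silyl ether keeps the bridging carbon at the non-activating alcohol level, survives base, hydride and heat, and is removed by fluoride in step 12.

Step 4
Reactants: 5 tert-butyl{1-[2-(methoxymethoxy)-4,6-dimethoxyphenyl]prop-2-yn-1-yloxy}dimethylsilane; 6 3-methylbut-2-enal
Product: 8 1-(tert-butyldimethylsilyloxy)-1-[2-(methoxymethoxy)-4,6-dimethoxyphenyl]-6-methylhept-5-en-2-yn-4-ol (diastereomer mixture), via lithium acetylide 7 (not isolated)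
Conditions: n-BuLi (1.0 equiv), THF, −78 °C; then 6, −78 to 0 °C; sat. aq. NH4Cl
Reagents that add atoms: none
Why: The terminal alkyne is by far the most acidic C–H, so one equivalent of n-BuLi at low temperature gives 7 without ortho-metalation of ring A; lithium acetylides add 1,2 to enals, and the new carbinol centre is oxidized away in step 5.

Step 5
Reactants: 8 1-(tert-butyldimethylsilyloxy)-1-[2-(methoxymethoxy)-4,6-dimethoxyphenyl]-6-methylhept-5-en-2-yn-4-ol
Product: 9 1-(tert-butyldimethylsilyloxy)-1-[2-(methoxymethoxy)-4,6-dimethoxyphenyl]-6-methylhept-5-en-2-yn-4-one (racemic)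
Conditions: MnO2, CH2Cl2, rt
Reagents that add atoms: none
Why: MnO2 oxidation of an alcohol that is both propargylic and allylic is fast and stops at the ketone; the silyl ether, the acetal and the trisubstituted alkene are inert.

Step 6
Reactants: 10 methyl acetoacetate
Product: 11 methyl 3-(trimethylsilyloxy)but-2-enoate (E/Z mixture)
Conditions: TMSCl, Et3N, hexane, rt
Reagents that add atoms: chlorotrimethylsilane, C[Si](C)(C)Cl
Why: O-silylation of the keto ester enol under amine base (silyl enol ether formation); only the ketone oxygen is silylated.

Step 7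
Reactants: 11 methyl 3-(trimethylsilyloxy)but-2-enoate
Product: 13 1-methoxy-1,3-bis(trimethylsilyloxy)buta-1,3-diene, via lithium dienolate 12 (not isolated)
Conditions: LiN(i-Pr)2, THF, −78 °C; then TMSCl, −78 °C to rt
Reagents that add atoms: chlorotrimethylsilane, C[Si](C)(C)Cl
Why: Kinetic gamma-deprotonation gives the ester dienolate 12, which is O-silylated to the ketene acetal (standard preparation of this diene); the ketene acetal geometry is irrelevant because that carbon becomes aromatic.

Step 8
Reactants: 9 1-(tert-butyldimethylsilyloxy)-1-[2-(methoxymethoxy)-4,6-dimethoxyphenyl]-6-methylhept-5-en-2-yn-4-one; 13 1-methoxy-1,3-bis(trimethylsilyloxy)buta-1,3-diene (2.5 equiv)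
Product: 16 1-[2-[(tert-butyldimethylsilyloxy)[2-(methoxymethoxy)-4,6-dimethoxyphenyl]methyl]-4,6-dihydroxyphenyl]-3-methylbut-2-en-1-one (racemic), via cycloadduct 14 (not isolated), via bis(trimethylsilyl) ether 15 (not isolated)
Conditions: PhMe, 90 °C (sealed tube); then 5% aq. citric acid, THF, 0 °C
Reagents that add atoms: none
Why: The electron-rich diene 13 and the electron-poor triple bond of 9 combine in a normal-demand [4+2] cycloaddition (at the polar extreme, a Mukaiyama–Michael addition followed by closure of the allenolate onto the silyloxy-methoxy carbenium carbon), and both pathways join the CH2 terminus of the diene to the alkyne carbon beta to the ketone (C6–C5) and the acetal carbon to the alpha carbon (C8a–C4a). Ring B is thereby closed as a six-membered carbocycle across the diene termini to give the 1,4-cyclohexadiene 14, which aromatizes by 1,4-elimination of methanol to 15, and the cold, weakly acidic work-up hydrolyses the two aryl O–SiMe3 bonds to 16. The closest known reaction type is the cycloaddition of 1-alkoxy-1,3-bis(silyloxy)butadienes with acetylenic ketones and esters to give resorcinols and resorcylates. The regiochemistry that places the acyl group ortho to the acetal-derived oxygen is secured because the alkyne is polarized by a single carbonyl group (the silyloxy carbinol at the other terminus is electronically neutral) and the largest HOMO coefficient of the diene sits on its unsubstituted CH2 terminus. Chemoselectivity for the alkyne over the enone follows from the poor dienophilicity of a beta,beta-dimethyl-substituted alkene and the small steric demand of a triple bond. Loss of methanol instead of trimethylsilanol from the mixed acetal carbon keeps the C8a–O–Si bond and so delivers the free C8a hydroxyl that step 9 needs, as is usual for mixed methyl silyl ketene acetal dienes. The acetal carbon of 14 is a transient stereocentre that vanishes on aromatization and the carbinol centre is untouched and racemic, so no stereocontrol is required. The work-up is kept mild because the silyl ether next to the trioxygenated ring A ionizes easily.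

Step 9
Reactants: 16 1-[2-[(tert-butyldimethylsilyloxy)[2-(methoxymethoxy)-4,6-dimethoxyphenyl]methyl]-4,6-dihydroxyphenyl]-3-methylbut-2-en-1-one
Product: 18 5-[(tert-butyldimethylsilyloxy)[2-(methoxymethoxy)-4,6-dimethoxyphenyl]methyl]-7-(methoxymethoxy)-2,2-dimethylchroman-4-one (racemic), via 7-hydroxychromanone 17 (not isolated)
Conditions: K2CO3, acetone, 40 °C; then MOMCl, 0 °C to rt
Reagents that add atoms: chloromethyl methyl ether, COCCl
Why: The C8a phenoxide closes the pyranone ring by 6-endo-trig oxa-Michael addition to the beta,beta-dimethyl enone (the usual fate of ortho-hydroxyaryl 3-methylbut-2-enoyl ketones); the remaining C7 phenoxide is then O-alkylated in the same flask, so that no free para-hydroxyl is carried through steps 10 and 11.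

Step 10
Reactants: 18 5-[(tert-butyldimethylsilyloxy)[2-(methoxymethoxy)-4,6-dimethoxyphenyl]methyl]-7-(methoxymethoxy)-2,2-dimethylchroman-4-one
Product: 19 5-[(tert-butyldimethylsilyloxy)[2-(methoxymethoxy)-4,6-dimethoxyphenyl]methyl]-7-(methoxymethoxy)-2,2-dimethylchroman-4-ol (diastereomer mixture)
Conditions: LiAlH4, THF, 0 °C; then H2O, 15% aq. NaOH, H2O
Reagents that add atoms: none
Why: Hydride reduction of the aryl ketone; LiAlH4 is chosen because the carbonyl is deactivated by the ortho and para oxygens and shielded by the C5 substituent, and the C4 diastereomers converge in step 11.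

Step 11
Reactants: 19 5-[(tert-butyldimethylsilyloxy)[2-(methoxymethoxy)-4,6-dimethoxyphenyl]methyl]-7-(methoxymethoxy)-2,2-dimethylchroman-4-ol
Product: 21 tert-butyl{[7-(methoxymethoxy)-2,2-dimethyl-2H-chromen-5-yl][2-(methoxymethoxy)-4,6-dimethoxyphenyl]methoxy}dimethylsilane (racemic), via sulfamate ester 20 (not isolated)
Conditions: Burgess reagent (MeO2CN(−)SO2N(+)Et3), PhMe, 60 °C
Reagents that add atoms: none
Why: Burgess dehydration: the sulfamate ester 20 of the benzylic alcohol collapses by syn-elimination within the ion pair to the conjugated C3=C4 bond under neutral conditions, so no free acid can ionize the ring A carbinol ether or cleave the acetals.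

Step 12
Reactants: 21 tert-butyl{[7-(methoxymethoxy)-2,2-dimethyl-2H-chromen-5-yl][2-(methoxymethoxy)-4,6-dimethoxyphenyl]methoxy}dimethylsilane
Product: 22 [7-(methoxymethoxy)-2,2-dimethyl-2H-chromen-5-yl][2-(methoxymethoxy)-4,6-dimethoxyphenyl]methanol (racemic)
Conditions: Bu4NF, THF, 0 °C to rt
Reagents that add atoms: none
Why: Fluoride-induced cleavage of the Si–O bond; the basic medium is tolerated by the chromene, the acetals and the easily ionized diaryl carbinol.

Step 13
Reactants: 22 [7-(methoxymethoxy)-2,2-dimethyl-2H-chromen-5-yl][2-(methoxymethoxy)-4,6-dimethoxyphenyl]methanol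
Product: 23 [7-(methoxymethoxy)-2,2-dimethyl-2H-chromen-5-yl][2-(methoxymethoxy)-4,6-dimethoxyphenyl]methanone
Conditions: Dess–Martin periodinane, NaHCO3, CH2Cl2, 0 °C to rt
Reagents that add atoms: none
Why: Dess–Martin oxidation of the secondary diaryl carbinol to the ketone under buffered, homogeneous conditions; no free phenol is present, the chromene double bond is not attacked, and the last stereocentre disappears.

Step 14
Reactants: 23 [7-(methoxymethoxy)-2,2-dimethyl-2H-chromen-5-yl][2-(methoxymethoxy)-4,6-dimethoxyphenyl]methanone
Product: 24 (2-hydroxy-4,6-dimethoxyphenyl)(7-hydroxy-2,2-dimethyl-2H-chromen-5-yl)methanone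
Conditions: HCl (aq., cat.), MeOH, 45 °C
Reagents that add atoms: none
Why: Acid-catalysed transacetalization of both methoxymethyl ethers to the solvent; the ether ortho to the carbonyl is the more labile, and 2,2-dimethylchromenes tolerate dilute methanolic acid at moderate temperature.

## Compound list

1 | 2-hydroxy-4,6-dimethoxybenzaldehyde | COc1cc(O)c(C=O)c(OC)c1 | starting material
2 | 2-(methoxymethoxy)-4,6-dimethoxybenzaldehyde | COCOc1cc(OC)cc(OC)c1C=O | intermediate
3 | ethynylmagnesium bromide | C#C[Mg]Br | starting material
4 | 1-[2-(methoxymethoxy)-4,6-dimethoxyphenyl]prop-2-yn-1-ol (racemic) | C#CC(O)c1c(OCOC)cc(OC)cc1OC | intermediate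
5 | tert-butyl{1-[2-(methoxymethoxy)-4,6-dimethoxyphenyl]prop-2-yn-1-yloxy}dimethylsilane (racemic) | C#CC(O[Si](C)(C)C(C)(C)C)c1c(OCOC)cc(OC)cc1OC | intermediate
6 | 3-methylbut-2-enal | CC(C)=CC=O | starting material
7 | {3-(tert-butyldimethylsilyloxy)-3-[2-(methoxymethoxy)-4,6-dimethoxyphenyl]prop-1-yn-1-yl}lithium (racemic) | [Li]C#CC(O[Si](C)(C)C(C)(C)C)c1c(OCOC)cc(OC)cc1OC | intermediate
8 | 1-(tert-butyldimethylsilyloxy)-1-[2-(methoxymethoxy)-4,6-dimethoxyphenyl]-6-methylhept-5-en-2-yn-4-ol (diastereomer mixture) | CC(C)=CC(O)C#CC(O[Si](C)(C)C(C)(C)C)c1c(OCOC)cc(OC)cc1OC | intermediate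
9 | 1-(tert-butyldimethylsilyloxy)-1-[2-(methoxymethoxy)-4,6-dimethoxyphenyl]-6-methylhept-5-en-2-yn-4-one (racemic) | CC(C)=CC(=O)C#CC(O[Si](C)(C)C(C)(C)C)c1c(OCOC)cc(OC)cc1OC | intermediate
10 | methyl acetoacetate | COC(=O)CC(C)=O | starting material
11 | methyl 3-(trimethylsilyloxy)but-2-enoate (E/Z mixture) | COC(=O)C=C(C)O[Si](C)(C)C | intermediate
12 | lithium 1-methoxy-3-(trimethylsilyloxy)buta-1,3-dien-1-olate | C=C(O[Si](C)(C)C)C=C(OC)O[Li] | intermediate
13 | 1-methoxy-1,3-bis(trimethylsilyloxy)buta-1,3-diene (geometry at the ketene acetal immaterial) | COC(O[Si](C)(C)C)=CC(=C)O[Si](C)(C)C | intermediate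
14 | 1-[2-[(tert-butyldimethylsilyloxy)[2-(methoxymethoxy)-4,6-dimethoxyphenyl]methyl]-6-methoxy-4,6-bis(trimethylsilyloxy)cyclohexa-1,4-dien-1-yl]-3-methylbut-2-en-1-one (diastereomer mixture) | COC1(O[Si](C)(C)C)C=C(O[Si](C)(C)C)CC(C(O[Si](C)(C)C(C)(C)C)c2c(OCOC)cc(OC)cc2OC)=C1C(=O)C=C(C)C | intermediate
15 | 1-[2-[(tert-butyldimethylsilyloxy)[2-(methoxymethoxy)-4,6-dimethoxyphenyl]methyl]-4,6-bis(trimethylsilyloxy)phenyl]-3-methylbut-2-en-1-one (racemic) | CC(C)=CC(=O)c1c(O[Si](C)(C)C)cc(O[Si](C)(C)C)cc1C(O[Si](C)(C)C(C)(C)C)c1c(OCOC)cc(OC)cc1OC | intermediate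
16 | 1-[2-[(tert-butyldimethylsilyloxy)[2-(methoxymethoxy)-4,6-dimethoxyphenyl]methyl]-4,6-dihydroxyphenyl]-3-methylbut-2-en-1-one (racemic) | CC(C)=CC(=O)c1c(O)cc(O)cc1C(O[Si](C)(C)C(C)(C)C)c1c(OCOC)cc(OC)cc1OC | intermediate
17 | 5-[(tert-butyldimethylsilyloxy)[2-(methoxymethoxy)-4,6-dimethoxyphenyl]methyl]-7-hydroxy-2,2-dimethylchroman-4-one (racemic) | CC1(C)CC(=O)c2c(O1)cc(O)cc2C(O[Si](C)(C)C(C)(C)C)c1c(OCOC)cc(OC)cc1OC | intermediate
18 | 5-[(tert-butyldimethylsilyloxy)[2-(methoxymethoxy)-4,6-dimethoxyphenyl]methyl]-7-(methoxymethoxy)-2,2-dimethylchroman-4-one (racemic) | CC1(C)CC(=O)c2c(O1)cc(OCOC)cc2C(O[Si](C)(C)C(C)(C)C)c1c(OCOC)cc(OC)cc1OC | intermediate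
19 | 5-[(tert-butyldimethylsilyloxy)[2-(methoxymethoxy)-4,6-dimethoxyphenyl]methyl]-7-(methoxymethoxy)-2,2-dimethylchroman-4-ol (diastereomer mixture) | CC1(C)CC(O)c2c(O1)cc(OCOC)cc2C(O[Si](C)(C)C(C)(C)C)c1c(OCOC)cc(OC)cc1OC | intermediate
20 | triethylammonium salt of the C4 O-[N-(methoxycarbonyl)sulfamate] of 19 (diastereomer mixture) | CC1(C)CC(OS(=O)(=O)[N-]C(=O)OC)c2c(O1)cc(OCOC)cc2C(O[Si](C)(C)C(C)(C)C)c1c(OCOC)cc(OC)cc1OC.CC[NH+](CC)CC | intermediate
21 | tert-butyl{[7-(methoxymethoxy)-2,2-dimethyl-2H-chromen-5-yl][2-(methoxymethoxy)-4,6-dimethoxyphenyl]methoxy}dimethylsilane (racemic) | CC1(C)C=Cc2c(O1)cc(OCOC)cc2C(O[Si](C)(C)C(C)(C)C)c1c(OCOC)cc(OC)cc1OC | intermediate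
22 | [7-(methoxymethoxy)-2,2-dimethyl-2H-chromen-5-yl][2-(methoxymethoxy)-4,6-dimethoxyphenyl]methanol (racemic) | CC1(C)C=Cc2c(O1)cc(OCOC)cc2C(O)c1c(OCOC)cc(OC)cc1OC | intermediate
23 | [7-(methoxymethoxy)-2,2-dimethyl-2H-chromen-5-yl][2-(methoxymethoxy)-4,6-dimethoxyphenyl]methanone | CC1(C)C=Cc2c(O1)cc(OCOC)cc2C(=O)c1c(OCOC)cc(OC)cc1OC | intermediate
24 | (2-hydroxy-4,6-dimethoxyphenyl)(7-hydroxy-2,2-dimethyl-2H-chromen-5-yl)methanone (CNP0142929.0) | COc1cc(O)c(C(=O)c2cc(O)cc3c2C=CC(C)(C)O3)c(OC)c1 | target

## Step count and least certain steps

Total: 14 steps. Longest linear sequence: 12 steps (steps 1 to 5 and 8 to 14); the diene branch is 2 steps (6 and 7).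

**Step 8 (key step).** Cycloaddition at the congested internal triple bond may be slower than thermal decay or protodesilylation of the diene. The diene may instead add in Mukaiyama fashion to the cross-conjugated dienone or its carbonyl. Aromatization may partly proceed with loss of silanol, leaving a methyl ether at C8a that cannot close the pyran ring. The ring A carbinol ether may ionize during release of the phenols. Partial early closure to 17 would be harmless, since step 9 converges on the same compound. Fallback: the pyran carbons are taken out of the cycloaddition. Setting out from 5, acetylide 7 would be acylated with N-methoxy-N-methylacetamide to 5-(tert-butyldimethylsilyloxy)-5-[2-(methoxymethoxy)-4,6-dimethoxyphenyl]pent-3-yn-2-one F1, a smaller and more electrophilic dienophile with no second unsaturated site. Cycloaddition with 13 under the conditions of step 8 would give the acetophenone 1-[2-[(tert-butyldimethylsilyloxy)[2-(methoxymethoxy)-4,6-dimethoxyphenyl]methyl]-4,6-dihydroxyphenyl]ethan-1-one F2, which cannot cyclize prematurely. The non-chelated para hydroxyl would be protected (MOMCl, i-Pr2NEt) to 1-[2-[(tert-butyldimethylsilyloxy)[2-(methoxymethoxy)-4,6-dimethoxyphenyl]methyl]-6-hydroxy-4-(methoxymethoxy)phenyl]ethan-1-one F3. Kabbe condensation with acetone and pyrrolidine (aldol condensation, then oxa-Michael closure) would return to the route at 18.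

**Step 11.** The C4 carbon and the silyloxy carbinol carbon sit on adjacent positions of ring B. Once C4 develops cationic character, capture by the neighbouring ether oxygen with loss of the silyl group (a five-membered cyclic ether) can compete with elimination. Sulfamate formation at the hindered hydroxyl may also be slow. Fallback: no cation is generated at C4. Setting out from 18, enolization and O-triflation (KN(SiMe3)2, PhNTf2, THF, −78 °C) would give 5-[(tert-butyldimethylsilyloxy)[2-(methoxymethoxy)-4,6-dimethoxyphenyl]methyl]-7-(methoxymethoxy)-2,2-dimethyl-2H-chromen-4-yl trifluoromethanesulfonate F4. Reduction of the vinyl triflate (Pd(OAc)2, PPh3, Et3N, HCO2H, DMF, 60 °C) would return to the route at 21, bypassing steps 10 and 11.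

**Step 9.** The chromanone carbonyl is forced into the plane of ring B next to the bulky C5 substituent, so the reversible conjugate addition may stall short of completion. Alkylation could then cap the C8a oxygen of open material. Fallback: the pyran ring is closed by electrocyclization instead. Setting out from 16, selective protection of the non-chelated C7 hydroxyl (MOMCl, i-Pr2NEt, CH2Cl2, 0 °C) would give 1-[2-[(tert-butyldimethylsilyloxy)[2-(methoxymethoxy)-4,6-dimethoxyphenyl]methyl]-6-hydroxy-4-(methoxymethoxy)phenyl]-3-methylbut-2-en-1-one F5. 1,2-Reduction (NaBH4, CeCl3·7H2O, MeOH, 0 °C) would give 3-[(tert-butyldimethylsilyloxy)[2-(methoxymethoxy)-4,6-dimethoxyphenyl]methyl]-2-(1-hydroxy-3-methylbut-2-en-1-yl)-5-(methoxymethoxy)phenol F6. Warming F6 in PhMe would expel water to an ortho-quinone methide that closes by oxa-electrocyclization, returning to the route at 21 and bypassing steps 9 to 11.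

**Step 13.** Ligand exchange at the hindered carbinol, which has three ortho substituents, may be slow. The free diaryl carbinol 22 next to the trioxygenated ring A may ionize on handling and be lost to substitution products. Fallback: the free carbinol is avoided altogether. Setting out from 21, hydride abstraction from the electron-rich diarylmethyl silyl ether with DDQ in wet CH2Cl2 would give the silyloxy carbenium ion, which loses the silyl group. This would return to the route at 23, bypassing step 12; no new compound is made.

## Further compounds

F1 | step 8 | 5-(tert-butyldimethylsilyloxy)-5-[2-(methoxymethoxy)-4,6-dimethoxyphenyl]pent-3-yn-2-one (racemic) | CC(=O)C#CC(O[Si](C)(C)C(C)(C)C)c1c(OCOC)cc(OC)cc1OC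
F2 | step 8 | 1-[2-[(tert-butyldimethylsilyloxy)[2-(methoxymethoxy)-4,6-dimethoxyphenyl]methyl]-4,6-dihydroxyphenyl]ethan-1-one (racemic) | CC(=O)c1c(O)cc(O)cc1C(O[Si](C)(C)C(C)(C)C)c1c(OCOC)cc(OC)cc1OC
F3 | step 8 | 1-[2-[(tert-butyldimethylsilyloxy)[2-(methoxymethoxy)-4,6-dimethoxyphenyl]methyl]-6-hydroxy-4-(methoxymethoxy)phenyl]ethan-1-one (racemic) | CC(=O)c1c(O)cc(OCOC)cc1C(O[Si](C)(C)C(C)(C)C)c1c(OCOC)cc(OC)cc1OC
F4 | step 11 | 5-[(tert-butyldimethylsilyloxy)[2-(methoxymethoxy)-4,6-dimethoxyphenyl]methyl]-7-(methoxymethoxy)-2,2-dimethyl-2H-chromen-4-yl trifluoromethanesulfonate (racemic) | CC1(C)C=C(OS(=O)(=O)C(F)(F)F)c2c(O1)cc(OCOC)cc2C(O[Si](C)(C)C(C)(C)C)c1c(OCOC)cc(OC)cc1OC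
F5 | step 9 | 1-[2-[(tert-butyldimethylsilyloxy)[2-(methoxymethoxy)-4,6-dimethoxyphenyl]methyl]-6-hydroxy-4-(methoxymethoxy)phenyl]-3-methylbut-2-en-1-one (racemic) | CC(C)=CC(=O)c1c(O)cc(OCOC)cc1C(O[Si](C)(C)C(C)(C)C)c1c(OCOC)cc(OC)cc1OC
F6 | step 9 | 3-[(tert-butyldimethylsilyloxy)[2-(methoxymethoxy)-4,6-dimethoxyphenyl]methyl]-2-(1-hydroxy-3-methylbut-2-en-1-yl)-5-(methoxymethoxy)phenol (diastereomer mixture) | CC(C)=CC(O)c1c(O)cc(OCOC)cc1C(O[Si](C)(C)C(C)(C)C)c1c(OCOC)cc(OC)cc1OC
F0 | step 13 | none | none
A1 | alternative 1 | (2-hydroxy-4,6-dimethoxyphenyl)[7-(methoxymethoxy)-2,2-dimethyl-2H-chromen-5-yl]methanone | COc1cc(O)c(C(=O)c2cc(OCOC)cc3c2C=CC(C)(C)O3)c(OC)c1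
A2 | alternative 1 | 7-(methoxymethoxy)-2,2-dimethyl-2H-chromene-5-carboxylic acid | COCOc1cc(C(=O)O)c2C=CC(C)(C)Oc2c1
A3 | alternative 1 | 3,5-dimethoxy-2-(trimethylsilyl)phenyl trifluoromethanesulfonate | COc1cc(OC)c([Si](C)(C)C)c(OS(=O)(=O)C(F)(F)F)c1
A4 | alternative 1 | 3,5-dimethoxybenzyne | COC1=CC(OC)=CC#C1
A5 | alternative 2 | methyl trans-2-(dimethoxymethyl)-4,6-dioxocyclohexane-1-carboxylate (racemic, one enantiomer drawn) | COC(=O)[C@@H]1C(=O)CC(=O)C[C@H]1C(OC)OC
A6 | alternative 2 | (E)-5,5-dimethoxypent-3-en-2-one | COC(OC)/C=C/C(C)=O
A7 | alternative 2 | dimethyl malonate | COC(=O)CC(=O)OC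
A8 | alternative 2 | methyl 2-(dimethoxymethyl)-4,6-dihydroxybenzoate | COC(=O)c1c(O)cc(O)cc1C(OC)OC
A9 | alternative 3 | 2-[(tert-butyldimethylsilyloxy)[7-(tert-butyldimethylsilyloxy)-2,2-dimethyl-2H-chromen-5-yl]methyl]-3,5-dimethoxyphenol (racemic) | COc1cc(O)c(C(O[Si](C)(C)C(C)(C)C)c2cc(O[Si](C)(C)C(C)(C)C)cc3c2C=CC(C)(C)O3)c(OC)c1
A10 | alternative 3 | 3-methoxycyclobut-2-en-1-one | COC1=CC(=O)C1
A11 | alternative 3 | tert-butyl{[5-[1-(tert-butyldimethylsilyloxy)-3-methoxyprop-2-yn-1-yl]-2,2-dimethyl-2H-chromen-7-yl]oxy}dimethylsilane (racemic) | COC#CC(O[Si](C)(C)C(C)(C)C)c1cc(O[Si](C)(C)C(C)(C)C)cc2c1C=CC(C)(C)O2
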